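The data were computed with constants of no real substance, and the scatter is random.

What is left in the midnight flask once G has gone (a reading of 0% at 10.0 min) is Q plus a rest these readings do not show. You take that rest to be E, which is your own assumption, and the split between the two carries the asked values.

| setting | midnight | summer | flask |
|---|---|---|---|
| G | 20 mM | 13 mM | 20 mM |
| remark | the very flask that is asked about, followed so far | run made earlier |  |
| time |  |  | 4.0 h |

- midnight (time / min: Q / %, G / %): 10.0: 81.2, 0; 15.0: 76.9, 0.5; 25.0: 70.5, 0; 40.0: 66.8, 0; 80.0: 63.5, 0.3; 120: 64.5, 0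
- summer (time / min: Q / %, G / %): 6.00: 86.6, 2.6; 20.0: 70.4, 0; 30.0: 69.1, 0.1; 50.0: 64.0, 0; 80.0: 63.8, 0; 90.0: 64.0, 0.6

(readings scatter by 1 percentage point)

- amount of Q in percent of the G charged, at 12 min, 1.0 h and 4.0 h

Take the given numbers in turn. The charge matters little: the summer flask with 13 mM and the midnight flask with 20 mM read 63.8% and 63.5% at 80.0 min, with a scatter of 1 percentage point. The exact late time matters little too, since the midnight flask reads 63.5% at 80.0 min and 64.5% at 120 min. The plateau matters: a point off there is a point off at 4.0 h. A point off in the midnight reading at 10.0 min carries over to 12 min, which lies close beside it. The decay time comes last, and it acts on the excess over the plateau.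

Now the numbers. At rest, Q -> E and its way back run equally fast, so dividing one rate by the other removes time and leaves a ratio, the equilibrium constant of Q <-> E.

Plateau of Q, mean of the late readings: 64.0%

Plateau ratio ρ = cE/cQ at rest: ρ = (1 − plateau)/plateau = 0.563

Decay time of the excess, midnight readings at 10.0 min and 25.0 min: τ = 15.5 min

Q at 12 min: 79.1%

Q at 1.0 h: 64.6%

Q at 4.0 h, far longer than τ: 64.0%

The forecast gives 79.3%, 64.8% and 64.5%, on a plateau that “fits Q <-> E reaching equilibrium”, and it stands above my value at 4.0 h.

The flask gives 80.3%, 64.7% and 64.5%.

    G → Q (k = 0.570 /min)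
    G → D (k = 0.0150 /min)
    D → J (k = 0.0360 /min)
    J → Q (k = 0.0360 /min)
    Q ⇌ E (K = 0.550, k = 0.0240 /min)

The half-life of Q by its forward step alone, with the way back not counted, is 0.48 h, shorter than the 4.0 h asked about. Now hold ρ against the flask on its way to rest. At 0.400 h the flask has Q at 71.0% and E at 26.9%, so cE/cQ is 0.379, less than ρ. At 2.00 h it has Q at 64.5% and E at 35.4%, and cE/cQ has risen to 0.549.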